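**Retrosynthetic overview**

1. Feature (lignan numbering: guaiacyl chain C7–C9, syringyl chain C7'–C9'): in the oxolane ring C7–O–C9'–C8'–C8, C8 (carrying carboxyl C9) and C8' (carrying the one-carbon branch C7') are cis neighbours, which is the α-carboxyl/β-vinyl pattern an ester-enolate Claisen shift leaves behind.
2. Target 18 ⇐ debenzylation of 17 ⇐ C7'–aryl bond by Friedel–Crafts arylation of lactol 15 with 2,6-dimethoxyphenol (γ-lactone ring closed last) ⇐ oxidative cleavage of the vinyl group of acid 12.
3. 12 ⇐ ring-contracting Ireland–Claisen shift (C8–C8' bond, oxolane ring) of the nine-membered Z-allylic lactone 9, whose C7–O–C9' ether is the future ring tether.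
4. 9 ⇐ ring-closing metathesis of allyl ether/allyl ester 8 ⇐ (S)-β-hydroxy ester 6 (C7 by asymmetric transfer hydrogenation) ⇐ β-keto ester 5 ⇐ acid 1, Meldrum's acid 2, allyl alcohol 3.
5. Ring order: nine-membered lactone (sacrificial), then oxolane, then γ-lactone. C7 is the only stereocentre set by a reagent; C8 and C8' follow from it in the key step, and C7' from the shape of the bicycle.

Key step: step 5

Assumption: 4-(benzyloxy)-3-methoxybenzoic acid (O-benzylated vanillic acid, commercial) is taken as starting material, and the target is read from its SMILES as the (3S,3aR,6S,6aS) isomer with both aryl groups exo on the cis-fused bicycle.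

**Route**

Step 1
Reactants: 1 4-(benzyloxy)-3-methoxybenzoic acid; 2 Meldrum's acid (2,2-dimethyl-1,3-dioxane-4,6-dione); 3 allyl alcohol (prop-2-en-1-ol)
Product: 5 prop-2-en-1-yl 3-[4-(benzyloxy)-3-methoxyphenyl]-3-oxopropanoate, via acyl Meldrum's acid 4 (not isolated)
Conditions: 2, DCC, DMAP, CH2Cl2, 0 °C → rt; filter, aq. KHSO4 wash; then 3 (5 equiv), toluene, 100 °C
Reagents that add atoms: none
Why: Carbodiimide acylation of Meldrum's acid should give 4, which on heating loses acetone and CO2 to an acylketene that allyl alcohol traps as the β-keto ester (Meldrum's acid β-keto ester synthesis).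

Step 2
Reactants: 5 prop-2-en-1-yl 3-[4-(benzyloxy)-3-methoxyphenyl]-3-oxopropanoate
Product: 6 prop-2-en-1-yl (3S)-3-[4-(benzyloxy)-3-methoxyphenyl]-3-hydroxypropanoate
Conditions: RuCl[(S,S)-TsDPEN](p-cymene) (1 mol%), HCO2H–Et3N (5:2), DMF, 40 °C
Reagents that add atoms: none
Why: Noyori–Ikariya asymmetric transfer hydrogenation of an aryl ketone, in which the (S,S)-TsDPEN ruthenium hydride should deliver hydride in the same sense as for acetophenone to set C7 as (S), while the outer-sphere catalyst leaves the allyl ester and the benzyl ether untouched.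

Step 3
Reactants: 6 prop-2-en-1-yl (3S)-3-[4-(benzyloxy)-3-methoxyphenyl]-3-hydroxypropanoate; 7 allyl bromide (3-bromoprop-1-ene)
Product: 8 prop-2-en-1-yl (3S)-3-[4-(benzyloxy)-3-methoxyphenyl]-3-(prop-2-en-1-yloxy)propanoate
Conditions: 7 (10 equiv), Ag2O, 4 Å MS, Et2O, dark, rt → 35 °C
Reagents that add atoms: none
Why: Silver-oxide-mediated Williamson-type O-alkylation runs under near-neutral conditions, so the β-hydroxy ester should be allylated without the retro-aldol or E1cB loss an alkali alkoxide would cause and without ionising the benzylic C7–O bond, leaving C7 unchanged.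

Step 4
Reactants: 8 prop-2-en-1-yl (3S)-3-[4-(benzyloxy)-3-methoxyphenyl]-3-(prop-2-en-1-yloxy)propanoate
Product: 9 (4S,7Z)-4-[4-(benzyloxy)-3-methoxyphenyl]-3,4,6,9-tetrahydro-2H-1,5-dioxonin-2-one
Conditions: second-generation Grubbs catalyst RuCl2(=CHPh)(PCy3)(H2IMes) (5 mol%), 1,4-benzoquinone (10 mol%), CH2Cl2 (2 mM), 40 °C
Reagents that add atoms: none
Why: Ring-closing metathesis with loss of ethene at high dilution should close the nine-membered lactone, a ring size that accommodates only the Z olefin and for which this closure is known for lactones and ethers.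

Step 5
Reactants: 9 (4S,7Z)-4-[4-(benzyloxy)-3-methoxyphenyl]-3,4,6,9-tetrahydro-2H-1,5-dioxonin-2-one
Product: 12 (2S,3S,4R)-2-[4-(benzyloxy)-3-methoxyphenyl]-4-ethenyloxolane-3-carboxylic acid, via silyl ketene acetal 10 (not isolated), via trimethylsilyl ester 11 (not isolated)
Conditions: Me3SiCl–Et3N (premixed, 3 equiv), KN(SiMe3)2 (1.3 equiv), THF–toluene, −78 °C; warm to rt, then 70 °C; 1 M HCl work-up
Reagents that add atoms: none
Why: Deprotonation at C8 in the presence of Me3SiCl should trap the lactone enolate as the ring-constrained (E)-silyl ketene acetal 10, which on warming undergoes a concerted [3,3] shift that forms C8–C8' as the allylic C–O bond breaks, and the silyl ester 11 is hydrolysed on work-up. The closest known reaction type is the Ireland–Claisen ring contraction of medium-ring Z-alkenyl lactones to cis-2-vinylcycloalkanecarboxylic acids, including nine-membered aza-lactones that give 2,3-trans-3,4-cis pyrrolidines. The oxolane ring is closed by C–C bond formation between the two termini of the 1,5-diene, which the three-atom tether C7–O–C9' already joins, so the nine-membered ring contracts by four atoms and the new ring forms in a 5-exo sense with the vinyl group left outside it. The tether forces a boat transition state, which together with the Z olefin and the cis-fixed ketene acetal sets C8 and C8' cis (carboxyl and vinyl on one face). The C7 aryl group should sit pseudo-equatorially on the forming ring and so select the face that puts the C8 carboxyl trans to it, giving (2S,3S,4R). The selectivity needed is O-silylation ahead of β-elimination of the C7 alkoxide, which in-situ trapping at −78 °C with the potassium amide is expected to secure.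

Step 6
Reactants: 12 (2S,3S,4R)-2-[4-(benzyloxy)-3-methoxyphenyl]-4-ethenyloxolane-3-carboxylic acid
Product: 15 (3aR,6S,6aS)-6-[4-(benzyloxy)-3-methoxyphenyl]-3-hydroxytetrahydro-1H,3H-furo[3,4-c]furan-1-one, via vicinal diol 13 (not isolated), via aldehyde acid 14 (not isolated)
Conditions: OsO4 (2 mol%), NaIO4 (4 equiv), 2,6-lutidine, dioxane–H2O (3:1), rt
Reagents that add atoms: osmium tetroxide, O=[Os](=O)(=O)=O; sodium periodate, [Na+].[O-]I(=O)(=O)=O (terminal oxidant that restores OsO4)
Why: Lemieux–Johnson oxidation should dihydroxylate the terminal vinyl group and cleave the diol while the lutidine buffer keeps the acid as its carboxylate, and the cis aldehyde acid then closes to the pseudo-acid lactol (either configuration at C3), which protects C8' from epimerisation.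

Step 7
Reactants: 15 (3aR,6S,6aS)-6-[4-(benzyloxy)-3-methoxyphenyl]-3-hydroxytetrahydro-1H,3H-furo[3,4-c]furan-1-one; 16 2,6-dimethoxyphenol
Product: 17 (3S,3aR,6S,6aS)-6-[4-(benzyloxy)-3-methoxyphenyl]-3-(4-hydroxy-3,5-dimethoxyphenyl)tetrahydro-1H,3H-furo[3,4-c]furan-1-one
Conditions: 16 (1.2 equiv), BF3·OEt2 (30 mol%), 4 Å MS, CH2Cl2, −20 → 0 °C
Reagents that add atoms: none
Why: Acid-promoted Friedel–Crafts arylation of a pseudo-acid, in which the lactol ionises to an acyloxycarbenium ion that the phenol should attack through the carbon para to its hydroxyl (the site its formylation and Mannich reactions also take) on the convex face of the cis-fused bicycle, placing the C7' aryl group exo, which is also the thermodynamic arrangement.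

Step 8
Reactants: 17 (3S,3aR,6S,6aS)-6-[4-(benzyloxy)-3-methoxyphenyl]-3-(4-hydroxy-3,5-dimethoxyphenyl)tetrahydro-1H,3H-furo[3,4-c]furan-1-one
Product: 18 (3S,3aR,6S,6aS)-6-(4-hydroxy-3-methoxyphenyl)-3-(4-hydroxy-3,5-dimethoxyphenyl)tetrahydro-1H,3H-furo[3,4-c]furan-1-one
Conditions: H2 (1 atm), 10% Pd/C, EtOAc, rt, stopped at consumption of 17
Reagents that add atoms: none
Why: Hydrogenolysis of the aryl benzyl ether should be faster than cleavage of the two benzylic ring C–O bonds under neutral conditions at 1 atm, and no stereocentre is touched.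

**Compound list**

1 | 4-(benzyloxy)-3-methoxybenzoic acid | COc1cc(C(=O)O)ccc1OCc1ccccc1 | starting material
2 | Meldrum's acid (2,2-dimethyl-1,3-dioxane-4,6-dione) | CC1(C)OC(=O)CC(=O)O1 | starting material
3 | allyl alcohol (prop-2-en-1-ol) | C=CCO | starting material
4 | 5-{[4-(benzyloxy)-3-methoxyphenyl](hydroxy)methylidene}-2,2-dimethyl-1,3-dioxane-4,6-dione | COc1cc(C(O)=C2C(=O)OC(C)(C)OC2=O)ccc1OCc1ccccc1 | intermediate (not isolated)
5 | prop-2-en-1-yl 3-[4-(benzyloxy)-3-methoxyphenyl]-3-oxopropanoate | COc1cc(C(=O)CC(=O)OCC=C)ccc1OCc1ccccc1 | intermediate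
6 | prop-2-en-1-yl (3S)-3-[4-(benzyloxy)-3-methoxyphenyl]-3-hydroxypropanoate | COc1cc([C@@H](O)CC(=O)OCC=C)ccc1OCc1ccccc1 | intermediate
7 | allyl bromide (3-bromoprop-1-ene) | C=CCBr | starting material
8 | prop-2-en-1-yl (3S)-3-[4-(benzyloxy)-3-methoxyphenyl]-3-(prop-2-en-1-yloxy)propanoate | COc1cc([C@@H](OCC=C)CC(=O)OCC=C)ccc1OCc1ccccc1 | intermediate
9 | (4S,7Z)-4-[4-(benzyloxy)-3-methoxyphenyl]-3,4,6,9-tetrahydro-2H-1,5-dioxonin-2-one | COc1cc([C@@H]2CC(=O)OC/C=C\CO2)ccc1OCc1ccccc1 | intermediate (key-step precursor)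
10 | (2E,4S,7Z)-4-[4-(benzyloxy)-3-methoxyphenyl]-2-[(trimethylsilyl)oxy]-6,9-dihydro-4H-1,5-dioxonine | COc1cc([C@@H]2/C=C(/O[Si](C)(C)C)OC/C=C\CO2)ccc1OCc1ccccc1 | intermediate (not isolated)
11 | trimethylsilyl (2S,3S,4R)-2-[4-(benzyloxy)-3-methoxyphenyl]-4-ethenyloxolane-3-carboxylate | COc1cc([C@H]2OC[C@H](C=C)[C@@H]2C(=O)O[Si](C)(C)C)ccc1OCc1ccccc1 | intermediate (not isolated)
12 | (2S,3S,4R)-2-[4-(benzyloxy)-3-methoxyphenyl]-4-ethenyloxolane-3-carboxylic acid | COc1cc([C@H]2OC[C@H](C=C)[C@@H]2C(=O)O)ccc1OCc1ccccc1 | intermediate (key-step product)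
13 | (2S,3S,4R)-2-[4-(benzyloxy)-3-methoxyphenyl]-4-(1,2-dihydroxyethyl)oxolane-3-carboxylic acid (carbinol epimers) | COc1cc([C@H]2OC[C@H](C(O)CO)[C@@H]2C(=O)O)ccc1OCc1ccccc1 | intermediate (not isolated)
14 | (2S,3S,4R)-2-[4-(benzyloxy)-3-methoxyphenyl]-4-formyloxolane-3-carboxylic acid | COc1cc([C@H]2OC[C@H](C=O)[C@@H]2C(=O)O)ccc1OCc1ccccc1 | intermediate (not isolated)
15 | (3aR,6S,6aS)-6-[4-(benzyloxy)-3-methoxyphenyl]-3-hydroxytetrahydro-1H,3H-furo[3,4-c]furan-1-one (either configuration at C3) | COc1cc([C@H]2OC[C@H]3[C@@H]2C(=O)OC3O)ccc1OCc1ccccc1 | intermediate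
16 | 2,6-dimethoxyphenol | COc1cccc(OC)c1O | starting material
17 | (3S,3aR,6S,6aS)-6-[4-(benzyloxy)-3-methoxyphenyl]-3-(4-hydroxy-3,5-dimethoxyphenyl)tetrahydro-1H,3H-furo[3,4-c]furan-1-one | COc1cc([C@H]2OC[C@H]3[C@@H]2C(=O)O[C@@H]3c2cc(OC)c(O)c(OC)c2)ccc1OCc1ccccc1 | intermediate
18 | (3S,3aR,6S,6aS)-6-(4-hydroxy-3-methoxyphenyl)-3-(4-hydroxy-3,5-dimethoxyphenyl)tetrahydro-1H,3H-furo[3,4-c]furan-1-one | COc1cc([C@H]2OC[C@H]3[C@@H]2C(=O)O[C@@H]3c2cc(OC)c(O)c(OC)c2)ccc1O | target

**Step count**

Total steps: 8. Longest linear sequence: 8 (from 1).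

**Steps most likely to fail**

Step 5 (key step). What may go wrong: β-elimination of the C7 ring alkoxide from the lactone enolate (ring opening to a cinnamate) may outrun O-silylation, or the shift may be slow enough that the ketene acetal is lost to C-silylation or hydrolysis, or face selection by the C7 aryl group may be incomplete. Fallback: avoid any β-alkoxy enolate by setting the C8/C8' relationship on a lactone and closing the oxolane afterwards at C7–O. This replaces steps 1 to 5; it sets out from commercial O-benzylvanillin (the aldehyde of acid 1) and comes back to the route at 12. The lithium enolate (LDA, THF, −78 °C) of (4S)-4-ethenyloxolan-2-one F1 (known in enantioenriched form, for example by conjugate addition of a vinylboron reagent to furan-2(5H)-one with Rh(acac)(C2H4)2 and a BINAP ligand) should add to O-benzylvanillin anti to the vinyl group to give the trans hydroxybenzyl lactone F2 as a carbinol mixture. LiAlH4 in THF should reduce F2 to triol F3. Camphorsulfonic acid in CH2Cl2 should ionise the benzylic alcohol so that the C9' hydroxyl closes the oxolane trans to the C8 substituent from either carbinol epimer (the closure used for 7,9'-epoxy lignans), giving alcohol F4. In F4 the C8 hydroxymethyl and C8' vinyl groups are cis, because the C7-bearing arm and the vinyl group were trans on the lactone. TEMPO with PhI(OAc)2 in MeCN–H2O should oxidise the primary alcohol to acid 12.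

Step 4. What may go wrong: intermolecular metathesis (dimer and oligomer formation) may compete with closure of the strained nine-membered ring, and ruthenium hydride species may isomerise the allyl ether. Fallback: close the ring at the acyl–oxygen bond with the Z olefin already in place. This sets out from 6 and comes back at 9. Alcohol 6 should be O-alkylated (Ag2O, Et2O, dark) with (2Z)-4-bromobut-2-en-1-yl acetate F5 (from 2,5-dihydrofuran and acetyl bromide) to give ether F6. LiOH in aqueous THF at 0 °C should remove both the allyl ester and the acetate to give seco acid F7. Yamaguchi macrolactonisation (2,4,6-trichlorobenzoyl chloride, Et3N, THF; then slow addition to DMAP in toluene at high dilution) should give lactone 9.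

Step 7. What may go wrong: the acid may also ionise the C7 benzylic ether or the newly formed C7' benzylic lactone, with capture by a second molecule of the phenol (ring opening, double arylation), or the phenol may react through a carbon meta to its hydroxyl. Fallback: bring in the syringyl ring as a nucleophilic aryl metal instead of by electrophilic substitution. This sets out from 15 and comes back at 18. 2-(Benzyloxy)-5-bromo-1,3-dimethoxybenzene F8 (from commercial 4-bromo-2,6-dimethoxyphenol, benzyl bromide and K2CO3) should be converted with Mg in THF into Grignard reagent F9. F9 (3 equiv, −78 → 0 °C) should open lactol 15 to its magnesium carboxylate aldehyde and add to the aldehyde to give hydroxy acid F10 as a carbinol mixture. TsOH in toluene should lactonise F10 by way of the benzylic cation, which funnels both carbinols to the exo lactone F11. Hydrogenolysis (H2, Pd/C, EtOAc) should remove both benzyl groups to give 18.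

Further compounds
F1 | step 5 | (4S)-4-ethenyloxolan-2-one | C=C[C@H]1COC(=O)C1
F2 | step 5 | (3S,4R)-3-{[4-(benzyloxy)-3-methoxyphenyl](hydroxy)methyl}-4-ethenyloxolan-2-one (carbinol epimers) | COc1cc(C(O)[C@H]2C(=O)OC[C@@H]2C=C)ccc1OCc1ccccc1
F3 | step 5 | (2R,3R)-2-{[4-(benzyloxy)-3-methoxyphenyl](hydroxy)methyl}-3-ethenylbutane-1,4-diol (carbinol epimers) | COc1cc(C(O)[C@@H](CO)[C@H](CO)C=C)ccc1OCc1ccccc1
F4 | step 5 | [(2S,3R,4R)-2-[4-(benzyloxy)-3-methoxyphenyl]-4-ethenyloxolan-3-yl]methanol | COc1cc([C@H]2OC[C@H](C=C)[C@@H]2CO)ccc1OCc1ccccc1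
F5 | step 4 | (2Z)-4-bromobut-2-en-1-yl acetate | CC(=O)OC/C=C\CBr
F6 | step 4 | prop-2-en-1-yl (3S)-3-{[(2Z)-4-(acetyloxy)but-2-en-1-yl]oxy}-3-[4-(benzyloxy)-3-methoxyphenyl]propanoate | COc1cc([C@@H](OC/C=C\COC(C)=O)CC(=O)OCC=C)ccc1OCc1ccccc1
F7 | step 4 | (3S)-3-[4-(benzyloxy)-3-methoxyphenyl]-3-{[(2Z)-4-hydroxybut-2-en-1-yl]oxy}propanoic acid | COc1cc([C@@H](OC/C=C\CO)CC(=O)O)ccc1OCc1ccccc1
F8 | step 7 | 2-(benzyloxy)-5-bromo-1,3-dimethoxybenzene | COc1cc(Br)cc(OC)c1OCc1ccccc1
F9 | step 7 | [4-(benzyloxy)-3,5-dimethoxyphenyl]magnesium bromide | COc1cc([Mg]Br)cc(OC)c1OCc1ccccc1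
F10 | step 7 | (2S,3S,4R)-2-[4-(benzyloxy)-3-methoxyphenyl]-4-{[4-(benzyloxy)-3,5-dimethoxyphenyl](hydroxy)methyl}oxolane-3-carboxylic acid (carbinol epimers) | COc1cc([C@H]2OC[C@H](C(O)c3cc(OC)c(OCc4ccccc4)c(OC)c3)[C@@H]2C(=O)O)ccc1OCc1ccccc1
F11 | step 7 | (3S,3aR,6S,6aS)-3-[4-(benzyloxy)-3,5-dimethoxyphenyl]-6-[4-(benzyloxy)-3-methoxyphenyl]tetrahydro-1H,3H-furo[3,4-c]furan-1-one | COc1cc([C@H]2OC[C@H]3[C@@H]2C(=O)O[C@@H]3c2cc(OC)c(OCc3ccccc3)c(OC)c2)ccc1OCc1ccccc1
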